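**Retrosynthetic overview**
- Target ⇒ one acyclic precursor: an ortho-(MOM-oxy)aryl phenylethynyl ketone carrying an (R)-1-(tert-butanesulfinylamino)-5-chloropentyl chain. The pyranone ring C (O1–C2, 6-endo) and the piperidine ring (N–C6, 6-exo-tet) both close in the last flask, pyranone first (acid), piperidine second (base).
- Ynone aryl–C(=O) bond ⇒ ring lithiation of the sulfinamide plus the Weinreb amide of phenylpropiolic acid.
- Benzylic aryl–C bond and the stereocentre ⇒ aryl Grignard (lithiation between two OMOM groups) plus the (R)-N-sulfinyl imine of 5-chloropentanal.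
- Arene ⇒ 5-methoxyresorcinol; its mirror symmetry makes both ring functionalisations regiochemically unambiguous. Ring A and the phenyl ring B are bought.

Assumption: 5-chloropentanal and N-methoxy-N-methyl-3-phenylprop-2-ynamide are bought as catalogue compounds (each is otherwise one routine step from 5-chloropentan-1-ol or phenylpropiolic acid).

**Step 1**
Reactants: 1 5-methoxyresorcinol (5-methoxybenzene-1,3-diol)
Product: 2 bis-MOM ether 1-methoxy-3,5-bis(methoxymethoxy)benzene
Conditions: MOMCl (2.5 equiv), i-Pr2NEt, CH2Cl2, 0 °C → rt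
Reagents that add atoms: chloromethyl methyl ether (MOMCl), COCCl
Why: Plain O-alkylation (MOM protection) of both phenols; the MOM ethers direct both later lithiations and fall off in the acid stage of step 5.

**Step 2**
Reactants: 3 5-chloropentanal; 4 (R)-2-methylpropane-2-sulfinamide
Product: 5 sulfinyl imine (R,E)-N-(5-chloropentylidene)-2-methylpropane-2-sulfinamide
Conditions: CuSO4 (2 equiv), CH2Cl2, rt
Reagents that add atoms: none
Why: Ellman condensation; CuSO4 acts as Lewis acid and desiccant and gives the (E)-aldimine without touching the primary chloride or the sulfur stereocentre.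

**Step 3**
Reactants: 2 bis-MOM ether 1-methoxy-3,5-bis(methoxymethoxy)benzene; 5 sulfinyl imine (R,E)-N-(5-chloropentylidene)-2-methylpropane-2-sulfinamide
Product: 8 sulfinamide (R)-N-[(1R)-5-chloro-1-[4-methoxy-2,6-bis(methoxymethoxy)phenyl]pentyl]-2-methylpropane-2-sulfinamide, via aryllithium 6 (not isolated), via arylmagnesium bromide 7 (not isolated)
Conditions: n-BuLi, Et2O, 0 °C → rt; MgBr2·OEt2, 0 °C; 5, toluene, −78 → −20 °C; H2O
Reagents that add atoms: none
Why: Directed ortho-metalation occurs at the doubly activated position between the two OMOM groups, and after Li→Mg exchange the aryl Grignard adds to the (R)-sulfinyl aldimine through the Ellman six-membered chelate (Mg on the sulfinyl oxygen, tert-butyl equatorial, non-coordinating solvent), which delivers the aryl group to the face giving the (R)-carbon; the minor diastereomer is removed by chromatography and the primary chloride survives at low temperature.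

**Step 4**
Reactants: 8 sulfinamide (R)-N-[(1R)-5-chloro-1-[4-methoxy-2,6-bis(methoxymethoxy)phenyl]pentyl]-2-methylpropane-2-sulfinamide; 9 N-methoxy-N-methyl-3-phenylprop-2-ynamide
Product: 11 ynone (R)-N-[(1R)-5-chloro-1-[4-methoxy-2,6-bis(methoxymethoxy)-3-(3-phenylprop-2-ynoyl)phenyl]pentyl]-2-methylpropane-2-sulfinamide, via dilithiated sulfinamide 10 (not isolated)
Conditions: s-BuLi (2.3 equiv), TMEDA, THF, −78 °C; 9, −78 → −40 °C; AcOH, −78 °C
Reagents that add atoms: none
Why: The first equivalent of base removes N–H (which shields sulfur and nitrogen), the second lithiates the only remaining kind of ring C–H (between OMOM and OMe, directed ortho-metalation; the two positions are equivalent by rotation about the aryl–C bond), and the Weinreb chelate stops the acylation at the ketone (Weinreb ketone synthesis); the stereocentre is not involved.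

**Step 5**
Reactants: 11 ynone (R)-N-[(1R)-5-chloro-1-[4-methoxy-2,6-bis(methoxymethoxy)-3-(3-phenylprop-2-ynoyl)phenyl]pentyl]-2-methylpropane-2-sulfinamide
Product: 13 7-hydroxy-5-methoxy-2-phenyl-8-[(2R)-piperidin-2-yl]-4H-chromen-4-one, via flavone ammonium chloride 12 (not isolated)
Conditions: HCl (4 M in dioxane), MeOH, 0 → 45 °C; evaporate; NaHCO3, NaI (cat.), MeCN–H2O, 50 °C
Reagents that add atoms: none
Why: Methanolic HCl cleaves both MOM acetals and the N-sulfinyl group, and the freed ortho-phenol closes onto the protonated ynone in a 6-endo oxa-Michael cyclisation (any HCl or MeOH adduct of the ynone gives the same pyranone by addition–elimination) while nitrogen stays masked as ammonium; neutralisation then frees the primary amine for a Finkelstein-assisted 6-exo-tet SN2 closure of the piperidine, and neither ring closure touches the benzylic stereocentre set in step 3.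

**Compound list**
1 | 5-methoxyresorcinol (5-methoxybenzene-1,3-diol) | COc1cc(O)cc(O)c1 | starting material
2 | 1-methoxy-3,5-bis(methoxymethoxy)benzene | COCOc1cc(OC)cc(OCOC)c1 | intermediate
3 | 5-chloropentanal | O=CCCCCCl | starting material
4 | (R)-2-methylpropane-2-sulfinamide | CC(C)(C)[S@@](=O)N | starting material
5 | (R,E)-N-(5-chloropentylidene)-2-methylpropane-2-sulfinamide | CC(C)(C)[S@@](=O)/N=C/CCCCCl | intermediate
6 | [4-methoxy-2,6-bis(methoxymethoxy)phenyl]lithium | [Li]c1c(OCOC)cc(OC)cc1OCOC | intermediate
7 | bromo[4-methoxy-2,6-bis(methoxymethoxy)phenyl]magnesium | Br[Mg]c1c(OCOC)cc(OC)cc1OCOC | intermediate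
8 | (R)-N-[(1R)-5-chloro-1-[4-methoxy-2,6-bis(methoxymethoxy)phenyl]pentyl]-2-methylpropane-2-sulfinamide | CC(C)(C)[S@@](=O)N[C@H](CCCCCl)c1c(OCOC)cc(OC)cc1OCOC | intermediate
9 | N-methoxy-N-methyl-3-phenylprop-2-ynamide | CON(C)C(=O)C#Cc1ccccc1 | starting material
10 | N-lithio, ring-3-lithio derivative of 8 (lithium on nitrogen and on the ring carbon between OMOM and OMe) | CC(C)(C)[S@@](=O)N([Li])[C@H](CCCCCl)c1c(OCOC)c([Li])c(OC)cc1OCOC | intermediate
11 | (R)-N-[(1R)-5-chloro-1-[4-methoxy-2,6-bis(methoxymethoxy)-3-(3-phenylprop-2-ynoyl)phenyl]pentyl]-2-methylpropane-2-sulfinamide | CC(C)(C)[S@@](=O)N[C@H](CCCCCl)c1c(OCOC)c(C(=O)C#Cc2ccccc2)c(OC)cc1OCOC | intermediate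
12 | 8-[(1R)-1-amino-5-chloropentyl]-7-hydroxy-5-methoxy-2-phenyl-4H-chromen-4-one hydrochloride | COc1cc(O)c([C@H](N)CCCCCl)c2oc(-c3ccccc3)cc(=O)c12.Cl | intermediate
13 | 7-hydroxy-5-methoxy-2-phenyl-8-[(2R)-piperidin-2-yl]-4H-chromen-4-one | COc1cc(O)c([C@H]2CCCCN2)c2oc(-c3ccccc3)cc(=O)c12 | target

**Totals**
Total step count: 5.
Longest linear sequence: 4 steps (1 → 2 → 8 → 11 → 13; step 2 is a one-step side branch).

**Three steps most likely to fail, with fallbacks**

Step 5 (double ring closure). The risks are 5-exo closure to an aurone if ynone survives into the basic stage, intermolecular N- or O-alkylation, and erosion of ee through retro-Mannich opening of the ortho-hydroxybenzylamine on prolonged heating; ee should be checked by chiral HPLC. The fallback closes the rings one at a time and sets out from 11. Diethylamine in EtOH at rt adds to the ynone to give the enaminone (R)-N-[(1R)-5-chloro-1-[3-[(E)-3-(diethylamino)-3-phenylprop-2-enoyl]-4-methoxy-2,6-bis(methoxymethoxy)phenyl]pentyl]-2-methylpropane-2-sulfinamide F6, which is inert to base and can only cyclise 6-endo. NaH in DMF at 0 °C then closes the piperidine at the sulfinamide stage to give the N-sulfinylpiperidine enaminone F7. HCl in MeOH at 45 °C followed by NaHCO3 removes MOM and sulfinyl groups and closes the pyranone by addition–elimination with loss of diethylamine, returning to the route at 13.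

Step 4 (second lithiation and acylation). The risks are incomplete ring lithiation of the N-lithiated substrate, attack of s-BuLi on the alkyl chloride, and addition of the released N,O-dimethylhydroxylamine to the ynone (that adduct would still converge to the pyranone in step 5). The fallback sets out from 8 and replaces the anionic chemistry by electrophilic substitution and palladium catalysis. NIS in MeCN at 0 °C iodinates the one free kind of ring position to give the aryl iodide (R)-N-[(1R)-5-chloro-1-[3-iodo-4-methoxy-2,6-bis(methoxymethoxy)phenyl]pentyl]-2-methylpropane-2-sulfinamide F5. Carbonylative Sonogashira coupling with phenylacetylene (PdCl2(PPh3)2, Et3N, CO 1 atm, THF, rt) then returns to the route at 11.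

Step 3 (aryl Grignard addition to an enolisable alkyl sulfinyl imine). The risks are α-deprotonation of the imine and a diastereoselectivity that is low, or even reversed if the ortho-OMOM groups disturb the chelate. The configuration of 8 should be confirmed before going on. The fallback reverses the polarity and sets out from 2. Lithiation with n-BuLi and quenching with DMF gives 4-methoxy-2,6-bis(methoxymethoxy)benzaldehyde F1. Condensation with (S)-2-methylpropane-2-sulfinamide and CuSO4 gives the aryl sulfinyl imine (S,E)-N-[[4-methoxy-2,6-bis(methoxymethoxy)phenyl]methylidene]-2-methylpropane-2-sulfinamide F2, which has no α-hydrogen. Cl(CH2)4MgBr (from 1-bromo-4-chlorobutane and Mg) in CH2Cl2 at −48 °C adds through the same chelate model to give (S)-N-[(1R)-5-chloro-1-[4-methoxy-2,6-bis(methoxymethoxy)phenyl]pentyl]-2-methylpropane-2-sulfinamide F3, the sulfur epimer of 8 with the same (R)-carbon. The conditions of step 4 convert it into the sulfur-epimeric ynone (S)-N-[(1R)-5-chloro-1-[4-methoxy-2,6-bis(methoxymethoxy)-3-(3-phenylprop-2-ynoyl)phenyl]pentyl]-2-methylpropane-2-sulfinamide F4, and the acid stage of step 5 removes the auxiliary, so the fallback returns to the route at 12.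

**Further compounds**
F1 | step 3 | 4-methoxy-2,6-bis(methoxymethoxy)benzaldehyde | O=Cc1c(OCOC)cc(OC)cc1OCOC
F2 | step 3 | (S,E)-N-[[4-methoxy-2,6-bis(methoxymethoxy)phenyl]methylidene]-2-methylpropane-2-sulfinamide | CC(C)(C)[S@](=O)/N=C/c1c(OCOC)cc(OC)cc1OCOC
F3 | step 3 | (S)-N-[(1R)-5-chloro-1-[4-methoxy-2,6-bis(methoxymethoxy)phenyl]pentyl]-2-methylpropane-2-sulfinamide | CC(C)(C)[S@](=O)N[C@H](CCCCCl)c1c(OCOC)cc(OC)cc1OCOC
F4 | step 3 | (S)-N-[(1R)-5-chloro-1-[4-methoxy-2,6-bis(methoxymethoxy)-3-(3-phenylprop-2-ynoyl)phenyl]pentyl]-2-methylpropane-2-sulfinamide | CC(C)(C)[S@](=O)N[C@H](CCCCCl)c1c(OCOC)c(C(=O)C#Cc2ccccc2)c(OC)cc1OCOC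
F5 | step 4 | (R)-N-[(1R)-5-chloro-1-[3-iodo-4-methoxy-2,6-bis(methoxymethoxy)phenyl]pentyl]-2-methylpropane-2-sulfinamide | CC(C)(C)[S@@](=O)N[C@H](CCCCCl)c1c(OCOC)c(I)c(OC)cc1OCOC
F6 | step 5 | (R)-N-[(1R)-5-chloro-1-[3-[(E)-3-(diethylamino)-3-phenylprop-2-enoyl]-4-methoxy-2,6-bis(methoxymethoxy)phenyl]pentyl]-2-methylpropane-2-sulfinamide | CC(C)(C)[S@@](=O)N[C@H](CCCCCl)c1c(OCOC)c(C(=O)/C=C(/N(CC)CC)c2ccccc2)c(OC)cc1OCOC
F7 | step 5 | (E)-3-(diethylamino)-1-[6-methoxy-2,4-bis(methoxymethoxy)-3-[(2R)-1-[(R)-tert-butylsulfinyl]piperidin-2-yl]phenyl]-3-phenylprop-2-en-1-one | CC(C)(C)[S@@](=O)N1CCCC[C@@H]1c1c(OCOC)c(C(=O)/C=C(/N(CC)CC)c2ccccc2)c(OC)cc1OCOC
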